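**Retrosynthetic overview**

1. The strategy rests on the benzene ring of the coumarin on C6 of the cyclohexene (C4a', C5', C6', C7', C8', C8a'): a 1,3-dioxygenated ring with oxygen on C7' and C8a' and the cyclohexene carbon C6 on C6' (ortho to O-7', para to O-8a'). A diazo-ketone Danheiser benzannulation forms C6'–C7', C7'–C8' and C8a'–C4a' from an (E)-α'-diazo enone carried on C6 and a tert-butyl ynol ether.
2. After the benzannulation: O-methylation at C7', release of the C8a' hydroxyl, ortho-formylation at C4a' and Wittig lactonisation close the pyranone ring.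
3. Last bond: Mizoroki–Heck arylation of the vinyl group on the quaternary carbon C1 with 6-bromo-7-methoxycoumarin gives the E-styryl link.
4. Before the benzannulation: a catalytic enantioselective Diels–Alder reaction of ethyl (E)-3-methyl-4-oxobut-2-enoate with (E)-1-silyl-2-methylbutadiene sets C1 and C6; later protodesilylation with allylic shift places the ring alkene at C4=C5.
5. Ring order: cyclohexene, then the benzene ring (key step), then its pyranone ring; the second coumarin is made separately and joined last.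

Key step: step 11

Numbering used in the text: cyclohexene C1 = quaternary carbon, C6 = aryl-bearing CH, C4=C5 = ring alkene; primed locants = coumarin on C6. The target is (1R,6S) in this numbering.

Assumption: the cationic oxazaborolidine from (R)-diphenylprolinol is taken to deliver the diene to the Si face at C3 of the enal (formyl C–H···O binding model, recalled rather than verified); if the first adduct proves antipodal, the (S)-catalyst is used with no other change.

Remark on spectator groups: C1 carries a vinyl group through the key step (from the Diels–Alder formyl group), so the second coumarin can be attached in one Heck step. The ynol ether oxygen carries tert-butyl, because tert-alkoxyethynes are made in two known steps, whereas O-selective silylation of the unsubstituted ynolate cannot be counted on.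

**Route**

Step 1
Reactants: 1 3-methyl-2,5-dihydrothiophene 1,1-dioxide (3-methyl-3-sulfolene)
Product: 2 3-methyl-2-(trimethylsilyl)-2,5-dihydrothiophene 1,1-dioxide (racemic)
Conditions: Me3SiCl (excess), LiN(SiMe3)2 added last, THF, −78 °C
Reagents that add atoms: chlorotrimethylsilane, C[Si](C)(C)Cl
Why: α-Sulfonyl carbanion silylation with in-situ quench; deprotonation should favour C2, where the allyl anion has the methyl on its central carbon, and the silyl chloride traps the anion before it can ring-open (any C5 isomer is removed by chromatography).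

Step 2
Reactants: 2 3-methyl-2-(trimethylsilyl)-2,5-dihydrothiophene 1,1-dioxide
Product: 3 (E)-trimethyl(2-methylbuta-1,3-dien-1-yl)silane
Conditions: neat, NaHCO3 (trace), 130 °C, diene distilled as formed
Reagents that add atoms: none
Why: Cheletropic extrusion of SO2 is disrotatory and turns the C2 substituent outward, so the (E)-1-silyl diene should result.

Step 3
Reactants: 3 (E)-trimethyl(2-methylbuta-1,3-dien-1-yl)silane; 4 ethyl (E)-3-methyl-4-oxobut-2-enoate
Product: 5 ethyl (1S,6S)-6-formyl-3,6-dimethyl-2-(trimethylsilyl)cyclohex-3-ene-1-carboxylate (silyl-bearing C2 unassigned)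
Conditions: (R)-B-(o-tolyl) oxazaborolidine from (R)-α,α-diphenylprolinol, protonated with HNTf2 (20 mol%), CH2Cl2, −78 → −40 °C; Et3N quench
Reagents that add atoms: none
Why: Catalytic enantioselective Diels–Alder reaction in which the boron-bound formyl group directs the silyl-bearing diene terminus (the most nucleophilic one through the 2-methyl group and β-silyl stabilisation) to C2 of the enal and the CH2 terminus to the methyl-bearing C3; suprafacial addition to the E alkene fixes formyl trans to ester (relative configuration of C1 and C6), and attack on the Si face of C3 of the catalyst-bound enal sets both centres in the absolute sense, while the configuration at the silyl carbon is of no consequence.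

Step 4
Reactants: 5 ethyl (1S,6S)-6-formyl-3,6-dimethyl-2-(trimethylsilyl)cyclohex-3-ene-1-carboxylate
Product: 6 ethyl (1S,6R)-6-ethenyl-3,6-dimethyl-2-(trimethylsilyl)cyclohex-3-ene-1-carboxylate
Conditions: Ph3PCH3Br, KN(SiMe3)2, THF, 0 °C; then 5, −78 → 0 °C
Reagents that add atoms: methyltriphenylphosphonium bromide, C[P+](c1ccccc1)(c1ccccc1)c1ccccc1.[Br-]
Why: Wittig methylenation, in which the unstabilised ylide should take the aldehyde far faster than the ester; the aldehyde α-carbon is quaternary and cannot epimerise.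

Step 5
Reactants: 6 ethyl (1S,6R)-6-ethenyl-3,6-dimethyl-2-(trimethylsilyl)cyclohex-3-ene-1-carboxylate
Product: 7 [(1S,6R)-6-ethenyl-3,6-dimethyl-2-(trimethylsilyl)cyclohex-3-en-1-yl]methanol
Conditions: i-Bu2AlH (2.5 equiv), CH2Cl2, −78 → 0 °C; aq potassium sodium tartrate
Reagents that add atoms: none
Why: Hydride reduction of the ester to the primary alcohol; the alkenes and the allylsilane are inert to the aluminium hydride at low temperature.

Step 6
Reactants: 7 [(1S,6R)-6-ethenyl-3,6-dimethyl-2-(trimethylsilyl)cyclohex-3-en-1-yl]methanol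
Product: 9 (E)-4-[(1R,6R)-6-ethenyl-3,6-dimethyl-2-(trimethylsilyl)cyclohex-3-en-1-yl]but-3-en-2-one, via silyl aldehyde 8 (not isolated)
Conditions: Dess–Martin periodinane, pyridine, CH2Cl2, 0 °C → rt, filtered; then (MeO)2P(O)CH2C(O)CH3, LiCl, i-Pr2NEt, MeCN, rt
Reagents that add atoms: dimethyl (2-oxopropyl)phosphonate, COP(=O)(CC(C)=O)OC
Why: Dess–Martin oxidation followed by Horner–Wadsworth–Emmons olefination under LiCl/amine conditions, mild enough to keep the α-stereocentre C6 (which at this stage is not yet allylic, because the silyl-bearing carbon still separates it from the ring alkene) and E-selective for the enone.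

Step 7
Reactants: 9 (E)-4-[(1R,6R)-6-ethenyl-3,6-dimethyl-2-(trimethylsilyl)cyclohex-3-en-1-yl]but-3-en-2-one
Product: 10 (E)-4-[(1S,6R)-6-ethenyl-3,6-dimethylcyclohex-2-en-1-yl]but-3-en-2-one
Conditions: CF3CO2H, CH2Cl2, 0 °C, short contact; aq NaHCO3
Reagents that add atoms: none
Why: Protodesilylation of the allylsilane with allylic transposition (SE2'), in which protonation at C3 gives the β-silyl tertiary cation and loss of silicon places the alkene at C4=C5, after the epimerisable aldehyde stage has been passed; the product alkene and the vinyl group are protonated far more slowly than the allylsilane.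

Step 8
Reactants: 10 (E)-4-[(1S,6R)-6-ethenyl-3,6-dimethylcyclohex-2-en-1-yl]but-3-en-2-one
Product: 12 (E)-1-diazo-4-[(1S,6R)-6-ethenyl-3,6-dimethylcyclohex-2-en-1-yl]but-3-en-2-one, via trifluoroacetyl diketone 11 (not isolated)
Conditions: LiN(SiMe3)2, THF, −78 °C; CF3CO2CH2CF3; aq HCl; then 4-acetamidobenzenesulfonyl azide, Et3N, H2O, MeCN, rt
Reagents that add atoms: 4-acetamidobenzenesulfonyl azide, CC(=O)Nc1ccc(cc1)S(=O)(=O)N=[N+]=[N-]; 2,2,2-trifluoroethyl trifluoroacetate, FC(F)(F)COC(=O)C(F)(F)F (atoms kept only in 11)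
Why: Detrifluoroacetylative diazo transfer, in which the kinetic α'-enolate of the methyl enone is trifluoroacetylated and the activated diketone takes the diazo group from the sulfonyl azide with loss of the trifluoroacetyl group; this is the standard entry to α'-diazo enones and leaves the hindered γ-hydrogen at C6 untouched.

Step 9
Reactants: 13 trichloroethene
Product: 15 (E)-1-tert-butoxy-1,2-dichloroethene, via dichloroethyne 14 (not isolated)
Conditions: KH, t-BuOH, THF, 0 °C; then 13, 0 °C → rt
Reagents that add atoms: tert-butanol, CC(C)(C)O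
Why: Elimination–addition, in which the alkoxide removes HCl from trichloroethene and tert-butoxide adds anti across the dichloroethyne formed; this is the known route to 1,2-dichlorovinyl ethers.

Step 10
Reactants: 15 (E)-1-tert-butoxy-1,2-dichloroethene
Product: 17 tert-butoxyethyne, via lithium tert-butoxyethynide 16 (not isolated)
Conditions: n-BuLi (2.2 equiv), THF, −78 → −40 °C; H2O, −78 °C; distilled, stored cold
Reagents that add atoms: n-butyllithium, [Li]CCCC (lithium kept only in 16)
Why: Elimination of LiCl and chlorine–lithium exchange with two equivalents of n-BuLi give the lithium alkoxyacetylide, which is protonated at low temperature; this is the known preparation of tert-alkoxyethynes.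

Step 11
Reactants: 12 (E)-1-diazo-4-[(1S,6R)-6-ethenyl-3,6-dimethylcyclohex-2-en-1-yl]but-3-en-2-one; 17 tert-butoxyethyne
Product: 22 5-tert-butoxy-2-[(1S,6R)-6-ethenyl-3,6-dimethylcyclohex-2-en-1-yl]phenol, via vinylketene 18 (not isolated), via vinylcyclobutenone 19 (not isolated), via dienylketene 20 (not isolated), via cyclohexadienone 21 (not isolated)
Conditions: 17 (3 equiv), ClCH2CH2Cl, hν (300 nm, Pyrex), 10–20 °C until 12 is consumed; excess 17 removed in vacuo; PhMe, 80 °C
Reagents that add atoms: none
Why: Irradiation expels N2 from 12 and the alkenyl group shifts to the carbene carbon (photochemical Wolff rearrangement), giving vinylketene 18, whose electrophilic carbonyl carbon is attacked by the unsubstituted, nucleophilic carbon of ynol ether 17 in a regioselective [2+2] cycloaddition that closes the four-membered ring of 19. Warming opens 19 by four-electron electrocyclic cleavage to dienylketene 20, which closes the benzene ring by thermal disrotatory six-electron electrocyclisation (new bond between the ketene carbon and the alkene carbon that carries the cyclohexenyl group) to dienone 21, and enolisation gives phenol 22. This is the diazo-ketone variant of the Danheiser benzannulation, known for aryl and alkenyl diazo ketones with alkoxy- and silyloxy-alkynes. No stereocentre is created: the sp3 carbons of 19 and 21 are lost on aromatisation, and C1 and C6 of the cyclohexene lie outside the reacting π system. The one selectivity required is the orientation of the [2+2] step, fixed by the polarisation of the ynol ether against the ketene, which places the two oxygens meta and the cyclohexenyl group ortho to the free hydroxyl; the ynol ether is also far more ketenophilic than the vinyl group or the ring alkene.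

Step 12
Reactants: 22 5-tert-butoxy-2-[(1S,6R)-6-ethenyl-3,6-dimethylcyclohex-2-en-1-yl]phenol
Product: 23 4-tert-butoxy-1-[(1S,6R)-6-ethenyl-3,6-dimethylcyclohex-2-en-1-yl]-2-methoxybenzene
Conditions: MeI, K2CO3, acetone, reflux
Reagents that add atoms: iodomethane, CI
Why: Williamson O-methylation of the only acidic site installs the C7' methoxyl; the aryl tert-butyl ether is stable to carbonate.

Step 13
Reactants: 23 4-tert-butoxy-1-[(1S,6R)-6-ethenyl-3,6-dimethylcyclohex-2-en-1-yl]-2-methoxybenzene
Product: 25 4-[(1S,6R)-6-ethenyl-3,6-dimethylcyclohex-2-en-1-yl]-3-methoxyphenol, via aryl silyl ether 24 (not isolated)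
Conditions: Me3SiOTf, 2,6-lutidine, CH2Cl2, 0 °C → rt; then K2CO3 (cat.), MeOH
Reagents that add atoms: trimethylsilyl trifluoromethanesulfonate, C[Si](C)(C)OS(=O)(=O)C(F)(F)F (atoms kept only in 24)
Why: Silyl-triflate-mediated cleavage of the aryl tert-butyl ether (O-silylation, loss of the tert-butyl cation as isobutene to the hindered base) followed by methanolysis of the aryl silyl ether; the buffered, non-protic conditions should spare the ring alkene, the vinyl group and the methyl ether.

Step 14
Reactants: 25 4-[(1S,6R)-6-ethenyl-3,6-dimethylcyclohex-2-en-1-yl]-3-methoxyphenol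
Product: 26 5-[(1S,6R)-6-ethenyl-3,6-dimethylcyclohex-2-en-1-yl]-2-hydroxy-4-methoxybenzaldehyde
Conditions: MgCl2, Et3N, (CH2O)n, MeCN, reflux; aq HCl
Reagents that add atoms: paraformaldehyde (as formaldehyde), C=O
Why: Magnesium-phenoxide ortho-formylation, which is confined to positions ortho to the hydroxyl and should take the open C4a' position para to the methoxyl over the crowded C8' between the two oxygens.

Step 15
Reactants: 26 5-[(1S,6R)-6-ethenyl-3,6-dimethylcyclohex-2-en-1-yl]-2-hydroxy-4-methoxybenzaldehyde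
Product: 28 6-[(1S,6R)-6-ethenyl-3,6-dimethylcyclohex-2-en-1-yl]-7-methoxy-2H-chromen-2-one, via hydroxycinnamate 27 (not isolated)
Conditions: Ph3P=CHCO2Et, PhNEt2, reflux
Reagents that add atoms: ethyl (triphenylphosphoranylidene)acetate, CCOC(=O)C=P(c1ccccc1)(c1ccccc1)c1ccccc1
Why: Wittig olefination with thermal E/Z isomerisation and lactonisation in hot N,N-diethylaniline, the standard conversion of salicylaldehydes into coumarins, closes the pyranone ring.

Step 16
Reactants: 29 5-bromo-2-hydroxy-4-methoxybenzaldehyde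
Product: 31 6-bromo-7-methoxy-2H-chromen-2-one, via bromo hydroxycinnamate 30 (not isolated)
Conditions: Ph3P=CHCO2Et, PhNEt2, reflux
Reagents that add atoms: ethyl (triphenylphosphoranylidene)acetate, CCOC(=O)C=P(c1ccccc1)(c1ccccc1)c1ccccc1
Why: The same Wittig olefination–lactonisation gives the aryl bromide partner in one step.

Step 17
Reactants: 28 6-[(1S,6R)-6-ethenyl-3,6-dimethylcyclohex-2-en-1-yl]-7-methoxy-2H-chromen-2-one; 31 6-bromo-7-methoxy-2H-chromen-2-one
Product: 32 7-methoxy-6-{(E)-2-[(1R,2S)-2-(7-methoxy-2-oxo-2H-chromen-6-yl)-1,4-dimethylcyclohex-3-en-1-yl]ethenyl}-2H-chromen-2-one (target)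
Conditions: Pd(OAc)2 (10 mol%), P(o-Tol)3 (30 mol%), Et3N, DMF, 100 °C
Reagents that add atoms: none
Why: Mizoroki–Heck arylation of a vinyl group on a quaternary carbon, in which the aryl group adds to the terminal carbon and β-hydride elimination is possible only toward the new benzylic position, so the linear E-styrene should form; the trisubstituted ring alkene and the coumarin C3=C4 bonds are much poorer acceptors, and neither stereocentre is touched.

**Compound list**

1 | 3-methyl-2,5-dihydrothiophene 1,1-dioxide (3-methyl-3-sulfolene) | CC1=CCS(=O)(=O)C1 | starting material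
2 | 3-methyl-2-(trimethylsilyl)-2,5-dihydrothiophene 1,1-dioxide (racemic) | CC1=CCS(=O)(=O)C1[Si](C)(C)C | intermediate
3 | (E)-trimethyl(2-methylbuta-1,3-dien-1-yl)silane | C=C/C(C)=C/[Si](C)(C)C | intermediate
4 | ethyl (E)-3-methyl-4-oxobut-2-enoate | CCOC(=O)/C=C(\C)C=O | starting material
5 | ethyl (1S,6S)-6-formyl-3,6-dimethyl-2-(trimethylsilyl)cyclohex-3-ene-1-carboxylate (C2 unassigned) | O=C[C@@]1(C)CC=C(C)C([Si](C)(C)C)[C@@H]1C(=O)OCC | intermediate
6 | ethyl (1S,6R)-6-ethenyl-3,6-dimethyl-2-(trimethylsilyl)cyclohex-3-ene-1-carboxylate (C2 unassigned) | C=C[C@@]1(C)CC=C(C)C([Si](C)(C)C)[C@@H]1C(=O)OCC | intermediate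
7 | [(1S,6R)-6-ethenyl-3,6-dimethyl-2-(trimethylsilyl)cyclohex-3-en-1-yl]methanol (C2 unassigned) | C=C[C@@]1(C)CC=C(C)C([Si](C)(C)C)[C@@H]1CO | intermediate
8 | (1S,6R)-6-ethenyl-3,6-dimethyl-2-(trimethylsilyl)cyclohex-3-ene-1-carbaldehyde (C2 unassigned) | C=C[C@@]1(C)CC=C(C)C([Si](C)(C)C)[C@@H]1C=O | intermediate (not isolated)
9 | (E)-4-[(1R,6R)-6-ethenyl-3,6-dimethyl-2-(trimethylsilyl)cyclohex-3-en-1-yl]but-3-en-2-one (C2 unassigned) | C=C[C@@]1(C)CC=C(C)C([Si](C)(C)C)[C@@H]1/C=C/C(C)=O | intermediate
10 | (E)-4-[(1S,6R)-6-ethenyl-3,6-dimethylcyclohex-2-en-1-yl]but-3-en-2-one | C=C[C@@]1(C)CCC(C)=C[C@@H]1/C=C/C(C)=O | intermediate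
11 | (E)-6-[(1S,6R)-6-ethenyl-3,6-dimethylcyclohex-2-en-1-yl]-1,1,1-trifluorohex-5-ene-2,4-dione | C=C[C@@]1(C)CCC(C)=C[C@@H]1/C=C/C(=O)CC(=O)C(F)(F)F | intermediate (not isolated)
12 | (E)-1-diazo-4-[(1S,6R)-6-ethenyl-3,6-dimethylcyclohex-2-en-1-yl]but-3-en-2-one | C=C[C@@]1(C)CCC(C)=C[C@@H]1/C=C/C(=O)C=[N+]=[N-] | intermediate (key-step precursor)
13 | trichloroethene | ClC=C(Cl)Cl | starting material
14 | dichloroethyne | ClC#CCl | intermediate (not isolated)
15 | (E)-1-tert-butoxy-1,2-dichloroethene | CC(C)(C)O/C(Cl)=C\Cl | intermediate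
16 | lithium tert-butoxyethynide | [Li]C#COC(C)(C)C | intermediate (not isolated)
17 | tert-butoxyethyne | C#COC(C)(C)C | intermediate (key-step precursor)
18 | (E)-4-[(1S,6R)-6-ethenyl-3,6-dimethylcyclohex-2-en-1-yl]buta-1,3-dien-1-one | C=C[C@@]1(C)CCC(C)=C[C@@H]1/C=C/C=C=O | intermediate (not isolated)
19 | 3-tert-butoxy-4-{(E)-2-[(1S,6R)-6-ethenyl-3,6-dimethylcyclohex-2-en-1-yl]ethenyl}cyclobut-2-en-1-one (C4 unassigned) | C=C[C@@]1(C)CCC(C)=C[C@@H]1/C=C/C1C(=O)C=C1OC(C)(C)C | intermediate (not isolated)
20 | (3E,5E)-3-tert-butoxy-6-[(1S,6R)-6-ethenyl-3,6-dimethylcyclohex-2-en-1-yl]hexa-1,3,5-trien-1-one | C=C[C@@]1(C)CCC(C)=C[C@@H]1/C=C/C=C(OC(C)(C)C)\C=C=O | intermediate (not isolated)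
21 | 3-tert-butoxy-6-[(1R,6R)-6-ethenyl-3,6-dimethylcyclohex-2-en-1-yl]cyclohexa-2,4-dien-1-one (dienone C6 unassigned) | C=C[C@@]1(C)CCC(C)=C[C@@H]1C1C=CC(OC(C)(C)C)=CC1=O | intermediate (not isolated)
22 | 5-tert-butoxy-2-[(1S,6R)-6-ethenyl-3,6-dimethylcyclohex-2-en-1-yl]phenol | C=C[C@@]1(C)CCC(C)=C[C@@H]1c1ccc(OC(C)(C)C)cc1O | intermediate (key-step product)
23 | 4-tert-butoxy-1-[(1S,6R)-6-ethenyl-3,6-dimethylcyclohex-2-en-1-yl]-2-methoxybenzene | C=C[C@@]1(C)CCC(C)=C[C@@H]1c1ccc(OC(C)(C)C)cc1OC | intermediate
24 | {4-[(1S,6R)-6-ethenyl-3,6-dimethylcyclohex-2-en-1-yl]-3-methoxyphenoxy}trimethylsilane | C=C[C@@]1(C)CCC(C)=C[C@@H]1c1ccc(O[Si](C)(C)C)cc1OC | intermediate (not isolated)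
25 | 4-[(1S,6R)-6-ethenyl-3,6-dimethylcyclohex-2-en-1-yl]-3-methoxyphenol | C=C[C@@]1(C)CCC(C)=C[C@@H]1c1ccc(O)cc1OC | intermediate
26 | 5-[(1S,6R)-6-ethenyl-3,6-dimethylcyclohex-2-en-1-yl]-2-hydroxy-4-methoxybenzaldehyde | C=C[C@@]1(C)CCC(C)=C[C@@H]1c1cc(C=O)c(O)cc1OC | intermediate
27 | ethyl (E)-3-{5-[(1S,6R)-6-ethenyl-3,6-dimethylcyclohex-2-en-1-yl]-2-hydroxy-4-methoxyphenyl}prop-2-enoate | C=C[C@@]1(C)CCC(C)=C[C@@H]1c1cc(/C=C/C(=O)OCC)c(O)cc1OC | intermediate (not isolated)
28 | 6-[(1S,6R)-6-ethenyl-3,6-dimethylcyclohex-2-en-1-yl]-7-methoxy-2H-chromen-2-one | C=C[C@@]1(C)CCC(C)=C[C@@H]1c1cc2ccc(=O)oc2cc1OC | intermediate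
29 | 5-bromo-2-hydroxy-4-methoxybenzaldehyde | COc1cc(O)c(C=O)cc1Br | starting material
30 | ethyl (E)-3-(5-bromo-2-hydroxy-4-methoxyphenyl)prop-2-enoate | CCOC(=O)/C=C/c1cc(Br)c(OC)cc1O | intermediate (not isolated)
31 | 6-bromo-7-methoxy-2H-chromen-2-one | COc1cc2oc(=O)ccc2cc1Br | intermediate
32 | 7-methoxy-6-{(E)-2-[(1R,2S)-2-(7-methoxy-2-oxo-2H-chromen-6-yl)-1,4-dimethylcyclohex-3-en-1-yl]ethenyl}-2H-chromen-2-one | COc1cc2oc(=O)ccc2cc1/C=C/[C@@]1(C)CCC(C)=C[C@@H]1c1cc2ccc(=O)oc2cc1OC | target

**Step count and risks**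

Total: 17 steps. Longest linear sequence: 14 steps (steps 1–8, 11–15 and 17, from 3-methyl-3-sulfolene).

Steps most likely to fail:

Step 11 (key step). The risk is diversion of the photochemical cascade before the [2+2] step: light-induced E/Z isomerisation of the enone or vinylketene followed by a 1,5-hydrogen shift, carbene insertion, or acylation of early-formed phenol by unreacted ketene. The fallback generates the same vinylketene in the dark. It sets out from 12: silver-catalysed Wolff rearrangement (PhCO2Ag, Et3N, THF–H2O, rt) gives the homologous acid (E)-4-[(1S,6R)-6-ethenyl-3,6-dimethylcyclohex-2-en-1-yl]but-3-enoic acid F4. Oxalyl chloride with catalytic DMF converts it into (E)-4-[(1S,6R)-6-ethenyl-3,6-dimethylcyclohex-2-en-1-yl]but-3-enoyl chloride F5. Slow addition of Et3N to F5 and 17 in toluene at 0–25 °C gives 18 by dehydrochlorination and then 19, and heating at 80 °C carries the mixture through 20 and 21. The fallback comes back to the route at 22.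

Step 3. The risk is insufficient facial or regiochemical control with the silyl diene, or premature protodesilylation of the allylsilane by the strongly acidic catalyst. The fallback sets out from 3 and 4 and replaces asymmetric induction by resolution. Me2AlCl in CH2Cl2 at −78 °C gives racemic adduct, that is 5 together with its enantiomer ethyl (1R,6R)-6-formyl-3,6-dimethyl-2-(trimethylsilyl)cyclohex-3-ene-1-carboxylate F1. Steps 4 and 5 applied to the racemate give, beside 6 and 7, the enantiomers ethyl (1R,6S)-6-ethenyl-3,6-dimethyl-2-(trimethylsilyl)cyclohex-3-ene-1-carboxylate F2 and [(1R,6S)-6-ethenyl-3,6-dimethyl-2-(trimethylsilyl)cyclohex-3-en-1-yl]methanol F3. The racemic alcohol is separated by preparative chromatography on an amylose tris(3,5-dimethylphenylcarbamate) stationary phase, and the fallback comes back to the route at 7.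

Step 17. The risk is slow insertion into the hindered vinyl group, with competing reduction of the bromide or arylation at the branched position. The fallback sets out from 28 and joins the fragments by metathesis and cross-coupling. Cross-metathesis with vinylboronic acid pinacol ester (second-generation Hoveyda–Grubbs catalyst, RuCl2(H2IMes)(=CH–C6H4-2-O-i-Pr), CH2Cl2, 40 °C) should give the E-alkenylboronate 7-methoxy-6-{(1S,6R)-3,6-dimethyl-6-[(E)-2-(4,4,5,5-tetramethyl-1,3,2-dioxaborolan-2-yl)ethenyl]cyclohex-2-en-1-yl}-2H-chromen-2-one F6. Suzuki–Miyaura coupling of F6 with 31 (Pd(dppf)Cl2, K3PO4, dioxane–H2O, 70 °C) then comes back to the route at 32.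

**Further compounds**

F1 | step 3 | ethyl (1R,6R)-6-formyl-3,6-dimethyl-2-(trimethylsilyl)cyclohex-3-ene-1-carboxylate (enantiomer of 5) | O=C[C@]1(C)CC=C(C)C([Si](C)(C)C)[C@H]1C(=O)OCC
F2 | step 3 | ethyl (1R,6S)-6-ethenyl-3,6-dimethyl-2-(trimethylsilyl)cyclohex-3-ene-1-carboxylate (enantiomer of 6) | C=C[C@]1(C)CC=C(C)C([Si](C)(C)C)[C@H]1C(=O)OCC
F3 | step 3 | [(1R,6S)-6-ethenyl-3,6-dimethyl-2-(trimethylsilyl)cyclohex-3-en-1-yl]methanol (enantiomer of 7) | C=C[C@]1(C)CC=C(C)C([Si](C)(C)C)[C@H]1CO
F4 | step 11 | (E)-4-[(1S,6R)-6-ethenyl-3,6-dimethylcyclohex-2-en-1-yl]but-3-enoic acid | C=C[C@@]1(C)CCC(C)=C[C@@H]1/C=C/CC(=O)O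
F5 | step 11 | (E)-4-[(1S,6R)-6-ethenyl-3,6-dimethylcyclohex-2-en-1-yl]but-3-enoyl chloride | C=C[C@@]1(C)CCC(C)=C[C@@H]1/C=C/CC(=O)Cl
F6 | step 17 | 7-methoxy-6-{(1S,6R)-3,6-dimethyl-6-[(E)-2-(4,4,5,5-tetramethyl-1,3,2-dioxaborolan-2-yl)ethenyl]cyclohex-2-en-1-yl}-2H-chromen-2-one | CC1(C)OB(/C=C/[C@@]2(C)CCC(C)=C[C@@H]2c2cc3ccc(=O)oc3cc2OC)OC1(C)C
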